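**Compound numbers used throughout:** 1 olivetol; 2 magnesium chelate of olivetolic acid; 3 olivetolic acid; 4 benzyl olivetolate; 5 hex-2-ynoic acid; 6 aryl hex-2-ynoate of ring B; 7 methyl acetoacetate; 8 dimethyl ketal of 7; 9 methyl (2E)-3-methoxybut-2-enoate; 10 lithium dienolate of 9; 11 silyl ketene acetal diene; 12 ring B silyl ether of 6; 13 cycloadduct; 14 benzyl ester of the depside; 15 stenosporic acid.

## Analysis of the target

Stenosporic acid (15) is a depside in which two benzene rings are joined by one aryl ester: ring A is a 2-hydroxy-4-methoxy-6-propylbenzoyl unit, and its carbonyl is bound to O-4 of ring B, a 2-hydroxy-6-pentylbenzoic acid. There is no stereocenter and no ring fusion, so the problem is entirely one of regiochemistry on two resorcinol-derived rings. The sensitive groups are the aryl ester link, which alkoxides, hydroxide and amines cleave, and the free salicylic acid of ring B, which decarboxylates on heating or in acid. Three features make the synthesis awkward. The ester carbonyl on ring A sits between two ortho substituents (C2–OH and C6–propyl), so a preformed ring A acid is a hindered acyl donor. The two oxygens of ring A must end up different (free OH at C2, methyl ether at C4). On ring B the acyl group must go to O-4 while O-2 stays free. That last point is helped by the molecule itself, because the C2 hydroxyl of ring B is hydrogen-bonded to the neighbouring carboxyl derivative and is much less nucleophilic than the C4 hydroxyl. The strategy rests on the pattern around C1 of ring A: C1 and C6 map onto the two sp carbons of a hex-2-ynoate, and C2–C5 with their oxygens at C2 and C4 map onto a 1,3-dioxygenated butadiene. If that ynoate is already the ester of O-4 of ring B, the depside bond is made from an unhindered linear acid, and ring A is then grown on it with its methyl ether in place.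

## Retrosynthetic reasoning

**15 to 14.** The O–CH2 bond of a benzyl ester on the ring B carboxyl is cut first. The free salicylic acid should appear last, because it decarboxylates easily and would interfere with every acylation and with the acid-sensitive diene. A benzyl ester is chosen because it leaves by hydrogenolysis under neutral conditions, which the aryl ester link tolerates; the forward step only has to cleave one benzylic C–O bond.

**14 to 6 and 11.** Ring A is opened at C1–C2 and C5–C6. C1 and C6 go back to the triple bond of the aryl ynoate 6, and C2–C5 go back to the four-carbon diene 11. These bonds are chosen over the ester C–O bond because cutting the ester would require a 2,6-disubstituted benzoic acid with its two oxygens already differentiated and one of them protected. What is gained is that ring A needs no separate synthesis or protecting group, the C4 methyl ether comes from 11, and the hindered ester exists before it becomes hindered. The forward reaction has to add the diene to an internal ynoate in one orientation, aromatize by loss of the ketal methoxy group, and leave both esters intact.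

**6 to 4 and 5.** The acyl–oxygen bond of the ynoate ester is cut, giving the phenol 4 and the linear acid 5. This is the depside bond of the target, formed here by a plain carbodiimide esterification. The forward step must acylate only the 4-hydroxyl of 4; the chelated 2-hydroxyl is expected to stay free.

**4 to 3 to 1.** The benzyl ester C–O bond is cut to give acid 3, and the aryl–carboxyl C–C bond of 3 is cut to give 1. The carboxylation has to go to C4 of 1 (ortho to one hydroxyl, para to the other) and not to C2 between the two hydroxyls. The esterification has to alkylate the carboxylate without touching the phenols.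

**11 to 9 to 7.** The O–Si bond of 11 is cut to give the vinylogous ester 9, and the enol ether C–O bond of 9 is cut to give the β-keto ester 7. The forward steps are O-methylation of the ketone as its enol ether, then γ-deprotonation and O-silylation. All four diene carbons and the future C4 methoxy group of ring A come from 7.

## Alternatives that were turned down

**Alternative 1: build ring B by an Alder–Rickert sequence with ring A already attached.**
- Disconnection: ring B is cut at C1–C2 and C5–C6 into benzyl oct-2-ynoate (A3) and a 5,5-dimethylcyclohexadiene, 5-[(tert-butyldimethylsilyl)oxy]-3,3-dimethylcyclohexa-1,5-dien-1-yl 2-(benzyloxy)-4-methoxy-6-propylbenzoate (A2). A2 carries the finished, benzyl-protected ring A as an enol ester.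
- Forward key step: [4+2] addition of A2 to A3 gives a bicyclo[2.2.2]octadiene, which loses its gem-dimethyl ethano bridge by retro-Diels–Alder reaction. The product is benzyl 4-{[2-(benzyloxy)-4-methoxy-6-propylbenzoyl]oxy}-2-[(tert-butyldimethylsilyl)oxy]-6-pentylbenzoate (A1).
- For: both oxygen donors of A2 polarize the diene the same way, so the orientation is secure. The dienophile A3 is a robust alkyl ynoate. Ring B is formed with its benzyl ester, so no resorcinol has to be carboxylated. On that point this alternative is stronger than the chosen route, which must carboxylate 1 regioselectively.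
- Against: ring A has to be made beforehand with O-2 protected and O-4 methylated, so the differentiation problem returns. The hindered 2,6-disubstituted ring A acyl group must be placed on a vinylogous acid oxygen, where C-acylation competes. The enol ester of A2 is an acyl donor and must survive the high temperatures that cycloreversion of such bridged adducts normally needs. A1 then needs desilylation and a double hydrogenolysis.
- Comparison: more steps, and the depside bond is still made from the hindered acid. In exchange for its carboxylation step, the chosen route makes that bond from an unhindered linear acid and forms ring A with the correct oxygen pattern.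

**Alternative 2: build ring B from a triketide pyrone by decarboxylative cycloaddition.**
- Disconnection: ring B is cut at C2–C3 and C1–C6 into 2-oxo-6-pentyl-2H-pyran-4-yl 2,4-dimethoxy-6-propylbenzoate (A5) and benzyl 3-methoxyprop-2-ynoate (A6).
- Forward key step: A6 adds across C3 and C6 of the pyrone, and the bridged lactone aromatizes in a decarboxylative retro-[4+2] step to benzyl 4-[(2,4-dimethoxy-6-propylbenzoyl)oxy]-2-methoxy-6-pentylbenzoate (A4).
- For: the pyrone core is the natural triketide lactone and is easy to make. The aromatization is irreversible. The polarity matches, since the nucleophilic C3 of the pyrone meets the methoxy-bearing β-carbon of A6. In irreversibility of the aromatizing step this alternative equals the chosen route.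
- Against: 2-pyrones are sluggish dienes that usually need forcing temperatures. A5 is a vinylogous mixed anhydride, so its aroyl group can be transferred or migrate under those conditions. A6 is a push–pull alkyne of limited stability, and its donor group lowers its dienophilicity. A4 carries three methyl ethers; the two ortho to carbonyls must be cleaved while the third, the benzyl ester and the depside ester survive, and a chelation-directed Lewis acid cleavage exposes both esters. Ring A must again be premade.
- Comparison: the chosen route needs no ether cleavage and no preformed ring A. Its dienophile is a stable aryl ynoate, and its diene is far more reactive than a pyrone.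

**Alternative 3: biomimetic aldol folding of a triketo aryl ester.**
- Disconnection: ring A is cut at C1–C6 to give benzyl 2-hydroxy-6-pentyl-4-[(3,5,7-trioxodecanoyl)oxy]benzoate (A8), which would be assembled on the 4-hydroxyl of 4.
- Forward key step: base-mediated aldol attack of the C2 methylene of A8 on its C7 ketone, then dehydration and enolization, gives benzyl 4-[(2,4-dihydroxy-6-propylbenzoyl)oxy]-2-hydroxy-6-pentylbenzoate (A7).
- For: it follows the biosynthesis and grows ring A on ring B, as the chosen route does, with no protecting group on ring A. The later methylation is credible, because the 4-hydroxyl of ring A in A7 is the only unchelated phenol; on that point it is not weaker than the chosen route in selectivity, only one step longer.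
- Against: A8 has several enolizable positions and three cyclization modes. Besides the desired C2-to-C7 aldol, the C6 carbon can attack C1 (Claisen) and the C5 enol oxygen can attack C1 (lactonization to a pyrone). Both of these expel the ring B phenoxide, and an aryl ester is a much better leaving group than the thioester of the natural system, so the depside bond is the likely casualty. Assembling the triketo chain on a phenol is delicate, and the basic methylation puts the aryl ester at risk again.
- Comparison: the chosen route closes ring A by a cycloaddition in which the ester carbonyl is never attacked, under neutral then mildly acidic conditions, and brings the methyl ether in with the diene.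

Key step: step 6

Assumption: the ketene acetal double bond of 11 is drawn 1E; its geometry disappears when that carbon becomes aromatic, so either isomer would serve.

## Route

Step 1
Reactants: 1 olivetol (5-pentylbenzene-1,3-diol)
Product: 3 olivetolic acid (2,4-dihydroxy-6-pentylbenzoic acid), via magnesium olivetolate chelate 2 (not isolated)
Conditions: MeOMgOCO2Me (2 M in DMF, 4 equiv), 120 °C, N2 sweep, 2 h; then cold 2 M HCl, 0 °C
Reagents that add atoms: methyl magnesium carbonate (MeOMgOCO2Me), [Mg+2].COC(=O)[O-].C[O-]
Why: Kolbe–Schmitt-type ortho-carboxylation of a resorcinol with methyl magnesium carbonate; attack at the carbon ortho to one hydroxyl and para to the other is expected, and the magnesium salicylate chelate 2 pulls the reversible reaction forward. Cold acidification limits decarboxylation of 3.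

Step 2
Reactants: 3 olivetolic acid
Product: 4 benzyl 2,4-dihydroxy-6-pentylbenzoate (benzyl olivetolate)
Conditions: BnBr (1.05 equiv), KHCO3 (1.2 equiv), DMF, rt
Reagents that add atoms: benzyl bromide, BrCc1ccccc1
Why: SN2 O-alkylation of the carboxylate; bicarbonate deprotonates only the carboxylic acid, so the phenols should not be benzylated, and room temperature avoids decarboxylation.

Step 3
Reactants: 4 benzyl 2,4-dihydroxy-6-pentylbenzoate; 5 hex-2-ynoic acid
Product: 6 benzyl 4-(hex-2-ynoyloxy)-2-hydroxy-6-pentylbenzoate
Conditions: DCC (1.1 equiv), DMAP (5 mol %), CH2Cl2, 0 °C to rt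
Reagents that add atoms: none
Why: Steglich esterification. The 2-hydroxyl is locked in a hydrogen bond to the ester carbonyl and is flanked by it, so the free 4-hydroxyl should be acylated selectively; low temperature and only catalytic DMAP limit conjugate addition to the ynoate.

Step 4
Reactants: 7 methyl acetoacetate
Product: 9 methyl (2E)-3-methoxybut-2-enoate, via methyl 3,3-dimethoxybutanoate 8 (not isolated)
Conditions: HC(OMe)3 (1.1 equiv), H2SO4 (cat.), neat, rt; then distil from a trace of TsOH
Reagents that add atoms: trimethyl orthoformate, COC(OC)OC
Why: Acid-catalysed ketalization of the ketone by the orthoester, then loss of methanol from ketal 8 on distillation, gives the conjugated enol ether. The E isomer, with methoxy anti to the ester, is the thermodynamically preferred one.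

Step 5
Reactants: 9 methyl (2E)-3-methoxybut-2-enoate
Product: 11 (1E)-1,3-dimethoxy-1-(trimethylsilyloxy)buta-1,3-diene, via lithium dienolate 10 (not isolated)
Conditions: LDA (1.1 equiv), THF, −78 °C; then TMSCl (1.2 equiv), −78 °C to rt; filter under Ar, distil
Reagents that add atoms: chlorotrimethylsilane, C[Si](C)(C)Cl
Why: γ-Deprotonation of the vinylogous ester gives the extended dienolate 10, which the hard silyl chloride traps on oxygen as the silyl ketene acetal; this is the standard preparation of 1,1,3-trioxygenated butadienes. The diene is moisture-sensitive and is used freshly distilled.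

Step 6
Reactants: 6 benzyl 4-(hex-2-ynoyloxy)-2-hydroxy-6-pentylbenzoate; 11 (1E)-1,3-dimethoxy-1-(trimethylsilyloxy)buta-1,3-diene
Product: 14 benzyl 2-hydroxy-4-[(2-hydroxy-4-methoxy-6-propylbenzoyl)oxy]-6-pentylbenzoate, via ring B trimethylsilyl ether 12 (not isolated), via cyclohexa-1,4-diene cycloadduct 13 (not isolated)
Conditions: N,O-bis(trimethylsilyl)acetamide (BSA, 1.5 equiv), PhMe, 60 °C, 1 h; then 11 (3 equiv), 110 °C, sealed tube, 24–48 h; then 1 M HCl, THF, 0 °C to rt
Reagents that add atoms: none
Why: Diels–Alder addition of a 1,1,3-trioxygenated butadiene to an acetylenic ester followed by aromatization, the known route from such dienes to 2-hydroxy-4-methoxybenzoates, applied here to an aryl ynoate. The chelated ring B phenol is first capped as silyl ether 12 so that it cannot protonate the ketene acetal. The addition is concerted but strongly asynchronous: the CH2 terminus of 11, toward which both the 3-methoxy and the ketene acetal oxygens push electron density, bonds to the propyl-bearing β-carbon of the ynoate, and the ketene acetal carbon then closes on the α-carbon, so that this [4+2] closure forms ring A as the six-membered carbocycle 13. Polarity matching alone fixes the orientation, so the ketal carbon becomes C2 next to the ester carbon and the enol ether carbon becomes C4. The aryl ester lowers the LUMO of the triple bond relative to an alkyl ynoate, which an internal ynoate needs. The ketal carbon of 13 is a transient stereocenter formed as a racemate; it is erased when acid ionizes the mixed ketal, methanol leaves and the ring CH2 loses a proton to give the arene, so no stereocenter remains. The trimethylsilyl ethers on both rings hydrolyse in the same work-up. Both esters see only neutral heat and dilute acid, and the C4 methyl ether arrives with 11, so no later O-methylation is needed.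

Step 7
Reactants: 14 benzyl 2-hydroxy-4-[(2-hydroxy-4-methoxy-6-propylbenzoyl)oxy]-6-pentylbenzoate
Product: 15 stenosporic acid (2-hydroxy-4-[(2-hydroxy-4-methoxy-6-propylbenzoyl)oxy]-6-pentylbenzoic acid)
Conditions: H2 (1 atm), Pd/C (10 wt % Pd), EtOAc, rt
Reagents that add atoms: none
Why: Hydrogenolysis of the benzyl ester under neutral conditions; the aryl ester link, the aryl methyl ether and both arenes are inert, and the salicylic acid is released without base or heat, so neither depside cleavage nor decarboxylation is expected.

## Compound list

1 | olivetol (5-pentylbenzene-1,3-diol) | CCCCCc1cc(O)cc(O)c1 | starting material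
2 | magnesium 2-carboxylato-5-hydroxy-3-pentylphenolate (magnesium olivetolate chelate, drawn as the 1:1 salt) | [Mg+2].CCCCCc1cc(O)cc([O-])c1C(=O)[O-] | intermediate (not isolated)
3 | olivetolic acid (2,4-dihydroxy-6-pentylbenzoic acid) | CCCCCc1cc(O)cc(O)c1C(=O)O | intermediate
4 | benzyl 2,4-dihydroxy-6-pentylbenzoate | CCCCCc1cc(O)cc(O)c1C(=O)OCc1ccccc1 | intermediate
5 | hex-2-ynoic acid | CCCC#CC(=O)O | starting material
6 | benzyl 4-(hex-2-ynoyloxy)-2-hydroxy-6-pentylbenzoate | CCCC#CC(=O)Oc1cc(O)c(C(=O)OCc2ccccc2)c(CCCCC)c1 | intermediate
7 | methyl acetoacetate | CC(=O)CC(=O)OC | starting material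
8 | methyl 3,3-dimethoxybutanoate | COC(=O)CC(C)(OC)OC | intermediate (not isolated)
9 | methyl (2E)-3-methoxybut-2-enoate | CO/C(C)=C/C(=O)OC | intermediate
10 | lithium (1Z)-1,3-dimethoxybuta-1,3-dien-1-olate | [Li+].C=C(OC)/C=C(\OC)[O-] | intermediate (not isolated)
11 | (1E)-1,3-dimethoxy-1-(trimethylsilyloxy)buta-1,3-diene | C=C(OC)/C=C(\OC)O[Si](C)(C)C | intermediate
12 | benzyl 4-(hex-2-ynoyloxy)-6-pentyl-2-(trimethylsilyloxy)benzoate | CCCC#CC(=O)Oc1cc(O[Si](C)(C)C)c(C(=O)OCc2ccccc2)c(CCCCC)c1 | intermediate (not isolated)
13 | benzyl 4-{[4,6-dimethoxy-2-propyl-6-(trimethylsilyloxy)cyclohexa-1,4-diene-1-carbonyl]oxy}-6-pentyl-2-(trimethylsilyloxy)benzoate, racemic at C6 of the cyclohexadiene | CCCCCc1cc(OC(=O)C2=C(CCC)CC(OC)=CC2(OC)O[Si](C)(C)C)cc(O[Si](C)(C)C)c1C(=O)OCc1ccccc1 | intermediate (not isolated)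
14 | benzyl 2-hydroxy-4-[(2-hydroxy-4-methoxy-6-propylbenzoyl)oxy]-6-pentylbenzoate | CCCCCc1cc(OC(=O)c2c(O)cc(OC)cc2CCC)cc(O)c1C(=O)OCc1ccccc1 | intermediate
15 | stenosporic acid (2-hydroxy-4-[(2-hydroxy-4-methoxy-6-propylbenzoyl)oxy]-6-pentylbenzoic acid) | CCCCCc1cc(OC(=O)c2c(O)cc(OC)cc2CCC)cc(O)c1C(=O)O | target

## Step count and risk

Total step count: 7. Longest linear sequence: 5 steps (steps 1, 2, 3, 6, 7); the diene arm (steps 4, 5) joins at step 6.

**Step 6 (key step).**
- What may go wrong: the internal, β-alkyl ynoate may add the diene slowly, and at the temperature needed the silyl ketene acetal may be lost to hydrolysis or O-to-C silyl migration faster than it cycloadds. The nucleophilic diene may attack the aryl ester carbonyl and cleave the link to ring B. On acidification the enol ether of 13 may hydrolyse before methanol is eliminated, which would leave a free hydroxyl where the C4 methyl ether should be.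
- Fallback, setting out from 4 and returning at 15: ring A is made by classical arene chemistry and attached as a preformed acid. Commercial 5-propylbenzene-1,3-diol F1 is formylated (Vilsmeier–Haack: POCl3, DMF, 0 °C to rt; aqueous NaOAc) to 2,4-dihydroxy-6-propylbenzaldehyde F2. The unchelated 4-hydroxyl is methylated (MeI, 1 equiv, K2CO3, acetone) to 2-hydroxy-4-methoxy-6-propylbenzaldehyde F3. The chelated hydroxyl is benzylated (BnBr, K2CO3, DMF, 60 °C) to 2-(benzyloxy)-4-methoxy-6-propylbenzaldehyde F4. Pinnick oxidation (NaClO2, NaH2PO4, 2-methylbut-2-ene, t-BuOH–H2O) gives 2-(benzyloxy)-4-methoxy-6-propylbenzoic acid F5. This acid is condensed with 4 by activation with trifluoroacetic anhydride in toluene at rt to give benzyl 4-{[2-(benzyloxy)-4-methoxy-6-propylbenzoyl]oxy}-2-hydroxy-6-pentylbenzoate F6. Hydrogenolysis of both benzyl groups (H2, Pd/C, EtOAc) then returns the route at 15.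

**Step 1.**
- What may go wrong: carboxylation may occur between the two hydroxyls instead of at the ortho/para position, and because the reaction is reversible the product may decarboxylate during the hot reaction or the acidic work-up.
- Fallback, setting out from 1 and returning at 3: an irreversible electrophilic substitution installs the carbon instead. Vilsmeier–Haack formylation of 1 (POCl3, DMF, 0 °C to rt; aqueous NaOAc) gives 2,4-dihydroxy-6-pentylbenzaldehyde F7. Acetylation (Ac2O, pyridine) gives 2,4-bis(acetyloxy)-6-pentylbenzaldehyde F8. Pinnick oxidation (NaClO2, NaH2PO4, 2-methylbut-2-ene, t-BuOH–H2O) gives 2,4-bis(acetyloxy)-6-pentylbenzoic acid F9. Saponification of the two acetates (aqueous NaOH, 0 °C to rt; cold dilute HCl) returns the route at 3.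

**Step 3.**
- What may go wrong: the phenol of 4 or DMAP may add in conjugate fashion to the activated triple bond once the aryl ynoate has formed, the O-acylisourea may rearrange to an N-acylurea, or both hydroxyls may be acylated.
- Fallback, setting out from 4 and 5 and returning at 6: the acylation is run under acidic, amine-free conditions. Acid 5 is converted in the flask with trifluoroacetic anhydride in toluene into hex-2-ynoic trifluoroacetic anhydride F10, which acylates the free 4-hydroxyl of 4 at rt; with no base or nucleophilic catalyst present, conjugate addition has no promoter.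

## Further compounds

F1 | step 6 | 5-propylbenzene-1,3-diol | CCCc1cc(O)cc(O)c1
F2 | step 6 | 2,4-dihydroxy-6-propylbenzaldehyde | CCCc1cc(O)cc(O)c1C=O
F3 | step 6 | 2-hydroxy-4-methoxy-6-propylbenzaldehyde | CCCc1cc(OC)cc(O)c1C=O
F4 | step 6 | 2-(benzyloxy)-4-methoxy-6-propylbenzaldehyde | CCCc1cc(OC)cc(OCc2ccccc2)c1C=O
F5 | step 6 | 2-(benzyloxy)-4-methoxy-6-propylbenzoic acid | CCCc1cc(OC)cc(OCc2ccccc2)c1C(=O)O
F6 | step 6 | benzyl 4-{[2-(benzyloxy)-4-methoxy-6-propylbenzoyl]oxy}-2-hydroxy-6-pentylbenzoate | CCCCCc1cc(OC(=O)c2c(OCc3ccccc3)cc(OC)cc2CCC)cc(O)c1C(=O)OCc1ccccc1
F7 | step 1 | 2,4-dihydroxy-6-pentylbenzaldehyde | CCCCCc1cc(O)cc(O)c1C=O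
F8 | step 1 | 2,4-bis(acetyloxy)-6-pentylbenzaldehyde | CCCCCc1cc(OC(C)=O)cc(OC(C)=O)c1C=O
F9 | step 1 | 2,4-bis(acetyloxy)-6-pentylbenzoic acid | CCCCCc1cc(OC(C)=O)cc(OC(C)=O)c1C(=O)O
F10 | step 3 | hex-2-ynoic trifluoroacetic anhydride | CCCC#CC(=O)OC(=O)C(F)(F)F
A1 | alternative 1 | benzyl 4-{[2-(benzyloxy)-4-methoxy-6-propylbenzoyl]oxy}-2-[(tert-butyldimethylsilyl)oxy]-6-pentylbenzoate | CCCCCc1cc(OC(=O)c2c(OCc3ccccc3)cc(OC)cc2CCC)cc(O[Si](C)(C)C(C)(C)C)c1C(=O)OCc1ccccc1
A2 | alternative 1 | 5-[(tert-butyldimethylsilyl)oxy]-3,3-dimethylcyclohexa-1,5-dien-1-yl 2-(benzyloxy)-4-methoxy-6-propylbenzoate | CCCc1cc(OC)cc(OCc2ccccc2)c1C(=O)OC1=CC(C)(C)CC(O[Si](C)(C)C(C)(C)C)=C1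
A3 | alternative 1 | benzyl oct-2-ynoate | CCCCCC#CC(=O)OCc1ccccc1
A4 | alternative 2 | benzyl 4-[(2,4-dimethoxy-6-propylbenzoyl)oxy]-2-methoxy-6-pentylbenzoate | CCCCCc1cc(OC(=O)c2c(OC)cc(OC)cc2CCC)cc(OC)c1C(=O)OCc1ccccc1
A5 | alternative 2 | 2-oxo-6-pentyl-2H-pyran-4-yl 2,4-dimethoxy-6-propylbenzoate | CCCCCc1cc(OC(=O)c2c(OC)cc(OC)cc2CCC)cc(=O)o1
A6 | alternative 2 | benzyl 3-methoxyprop-2-ynoate | COC#CC(=O)OCc1ccccc1
A7 | alternative 3 | benzyl 4-[(2,4-dihydroxy-6-propylbenzoyl)oxy]-2-hydroxy-6-pentylbenzoate | CCCCCc1cc(OC(=O)c2c(O)cc(O)cc2CCC)cc(O)c1C(=O)OCc1ccccc1
A8 | alternative 3 | benzyl 2-hydroxy-6-pentyl-4-[(3,5,7-trioxodecanoyl)oxy]benzoate | CCCC(=O)CC(=O)CC(=O)CC(=O)Oc1cc(O)c(C(=O)OCc2ccccc2)c(CCCCC)c1
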